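**Retrosynthetic overview**

1. Numbering: C1 is the amide carbonyl and C2–C15 run along the ansa chain to the benzylic carbon C15. C16–C21 are the quinone ring carbons (C16 bears C15, C17 the OH, C20 the N). The oxane is O–C11–C12–C13–C14–C15.
2. Last ring: the 19-membered lactam (N–C1), closed on a seco amino acid; the arene is then oxidised and its C17 methyl ether hydrolysed. The chain is grown on the oxane: C3–C4 by B-alkyl Suzuki–Miyaura coupling, C6–C7 by methoxyallylboration, C8=C9 by Wittig olefination, C10–C11 by axial addition of a chiral titanium enolate to the C11 oxocarbenium ion.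
3. First ring: the oxane, made as its δ-lactone (C11 as C=O). The key step disconnects C13–C14 and O–C15 together. Its precursor is an aryl ester that ties (S)-2-methoxysuccinic acid (C11–C13 plus one extra carboxyl carbon, as a redox-active ester) through the C17 oxygen to an (E)-propenylarene (C14=C15).
4. Enabling feature: C15 is benzylic to an electron-rich ring and the C17 oxygen is ortho to C16, so O17–C17–C16–C15 can span C11 and C15. A temporary eight-membered aryl ester ring (C11, O17, C17, C16, C15, C14, C13, C12) is closed by a radical, stitched across (carbonyl O of C11 to C15) to a 2,8-dioxabicyclo[3.3.1]nonane cation, and hydrolysed to the pyranone with release of O17 as the phenol.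
5. Stereocontrol: C12 comes from L-malic acid and sets C14 and C15 in the key step, then C11. C10 comes from the auxiliary, C6 and C7 from the borane; both alkenes are E by construction.

Key step: step 9

Remark: the oxidation in the last step may give the para- or the ortho-quinone; both are vinylogous methyl esters that hydrolyse to the same 2-hydroxy-1,4-benzoquinone, so only the para-quinone is drawn.

**Route**

Step 1
Reactants: 1 2,5-dimethoxyphenol; 2 allyl bromide
Product: 3 2-(allyloxy)-1,4-dimethoxybenzene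
Conditions: K2CO3, acetone, reflux
Reagents that add atoms: none
Why: Williamson etherification of the phenoxide with a primary allylic bromide.

Step 2
Reactants: 3 2-(allyloxy)-1,4-dimethoxybenzene
Product: 4 2-allyl-3,6-dimethoxyphenol
Conditions: N,N-diethylaniline, 190 °C
Reagents that add atoms: none
Why: Aromatic Claisen rearrangement; the only free ortho position takes the allyl group, which places it between the hydroxyl and a methoxy group.

Step 3
Reactants: 4 2-allyl-3,6-dimethoxyphenol
Product: 5 3,6-dimethoxy-2-[(E)-prop-1-enyl]phenol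
Conditions: RuHCl(CO)(PPh3)3 (2 mol%), toluene, 80 °C
Reagents that add atoms: none
Why: Ruthenium hydride-catalysed alkene isomerisation (hydrometalation and β-hydride elimination) into conjugation, the E isomer being the thermodynamic product.

Step 4
Reactants: 6 dimethyl (S)-malate
Product: 7 dimethyl (S)-2-methoxysuccinate
Conditions: MeI, Ag2O, MeCN, 40 °C, dark
Reagents that add atoms: iodomethane, CI
Why: Silver oxide-mediated O-methylation under non-basic conditions, so the stereocentre (the later C12) is not touched.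

Step 5
Reactants: 7 dimethyl (S)-2-methoxysuccinate
Product: 8 (S)-2-methoxysuccinic acid
Conditions: 6 M HCl, reflux
Reagents that add atoms: water, O
Why: Acid-catalysed ester hydrolysis, chosen over saponification to avoid β-elimination of methanol.

Step 6
Reactants: 8 (S)-2-methoxysuccinic acid
Product: 9 (S)-2-methoxysuccinic anhydride
Conditions: acetyl chloride, reflux; evaporation
Reagents that add atoms: none
Why: Cyclodehydration of a succinic acid to the five-membered anhydride through the mixed anhydride.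

Step 7
Reactants: 9 (S)-2-methoxysuccinic anhydride; 5 3,6-dimethoxy-2-[(E)-prop-1-enyl]phenol
Product: 10 (S)-4-{3,6-dimethoxy-2-[(E)-prop-1-enyl]phenoxy}-3-methoxy-4-oxobutanoic acid
Conditions: Et3N, DMAP (cat.), CH2Cl2, 0 °C to rt; dilute HCl wash
Reagents that add atoms: none
Why: DMAP-catalysed ring opening of the unsymmetrical anhydride by the phenol at the carbonyl next to the methoxy-bearing carbon (the more electrophilic one), which should give the aryl ester at C11 and leave the other carboxyl free.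

Step 8
Reactants: 10 (S)-4-{3,6-dimethoxy-2-[(E)-prop-1-enyl]phenoxy}-3-methoxy-4-oxobutanoic acid
Product: 11 1-{3,6-dimethoxy-2-[(E)-prop-1-enyl]phenyl} 4-(1,3-dioxoisoindolin-2-yl) (S)-2-methoxysuccinate
Conditions: N-hydroxyphthalimide, DIC, DMAP (cat.), CH2Cl2, rt
Reagents that add atoms: N-hydroxyphthalimide, ON1C(=O)c2ccccc2C1=O
Why: Carbodiimide esterification of the free acid gives the redox-active N-acyloxyphthalimide.

Step 9
Reactants: 11 1-{3,6-dimethoxy-2-[(E)-prop-1-enyl]phenyl} 4-(1,3-dioxoisoindolin-2-yl) (S)-2-methoxysuccinate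
Product: 13 (3S,5S,6S)-6-(2-hydroxy-3,6-dimethoxyphenyl)-3-methoxy-5-methyloxan-2-one, via bridged dioxocarbenium ion 12 (not isolated)
Conditions: fac-Ir(ppy)3 (2 mol%), H2O (10 equiv), degassed MeCN, 5 mM, blue LEDs (450 nm), 25 °C
Reagents that add atoms: water, O
Why: Proposed new method: the excited iridium catalyst reduces the N-acyloxyphthalimide, loss of CO2 gives the primary C13 radical, this adds to C14 of the tethered (E)-propenyl group, and the benzylic C15 radical is oxidised by the tetravalent iridium to a cation that the ester carbonyl oxygen captures across the ring; water then hydrolyses ion 12 with loss of the better leaving group, the phenoxide, so the aryl ester becomes the δ-lactone and the phenol is set free. The closest known reactions are the photoredox decarboxylative oxyalkylation and carbolactonisation of styrenes with redox-active esters (radical–polar crossover) and the 8-endo cyclisation of ester-tethered radicals; their union in a tethered form with acyl transfer is not known. The temporary eight-membered aryl ester ring closes in the 8-endo-trig mode (it gives the benzylic radical, 7-exo would give an unstabilised one), and the six-membered ring closes by transannular attack of the C11 carbonyl oxygen on C15, a 1,5 relation that gives the chair–chair 2,8-dioxabicyclo[3.3.1]nonane skeleton. C14: the E alkene inside the forming ring keeps the methyl anti to the C15–aryl bond, and the chair-like arrangement puts the C12 methoxy group equatorial, away from this axial methyl, so C12 from malic acid fixes C14; C15: the carbonyl oxygen can only reach the face that makes the aryl bond the second axial bridge, which after collapse means aryl trans to methyl and cis to the C12 methoxy group. The step needs ring closure to beat bimolecular addition and hydrogen abstraction, which the tether and the dilution secure, and it needs a substrate without a competing 5-exo acceptor, which is why it is run before the trisubstituted alkene of the chain exists.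

Step 10
Reactants: 13 (3S,5S,6S)-6-(2-hydroxy-3,6-dimethoxyphenyl)-3-methoxy-5-methyloxan-2-one
Product: 14 (3S,5S,6S)-3-methoxy-5-methyl-6-(2,3,6-trimethoxyphenyl)oxan-2-one
Conditions: MeI, K2CO3, DMF, 0 °C to rt
Reagents that add atoms: iodomethane, CI
Why: Williamson methylation of the phenoxide, which also blocks any later quinone methide opening of the benzylic lactone.

Step 11
Reactants: 14 (3S,5S,6S)-3-methoxy-5-methyl-6-(2,3,6-trimethoxyphenyl)oxan-2-one
Product: 15 (3S,5S,6S)-3-methoxy-5-methyl-6-(2,3,6-trimethoxy-5-nitrophenyl)oxan-2-one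
Conditions: HNO3 (70%), AcOH, 10 °C
Reagents that add atoms: nitric acid, O[N+](=O)[O-]
Why: Electrophilic aromatic nitration at the free position that is ortho to one methoxy group and para to another (the later C20), the other free position being less activated.

Step 12
Reactants: 15 (3S,5S,6S)-3-methoxy-5-methyl-6-(2,3,6-trimethoxy-5-nitrophenyl)oxan-2-one
Product: 17 (3S,5S,6S)-3-methoxy-5-methyl-6-(2,3,6-trimethoxy-5-nitrophenyl)oxan-2-yl acetate (anomer mixture), via diisobutylaluminium lactolate 16 (not isolated)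
Conditions: i-Bu2AlH, CH2Cl2, −78 °C; then pyridine, DMAP, Ac2O, −78 °C to rt
Reagents that add atoms: acetic anhydride, CC(=O)OC(C)=O
Why: Reductive acetylation of a lactone: the aluminium hemiacetal is acetylated in the flask before it can open.

Step 13
Reactants: 17 (3S,5S,6S)-3-methoxy-5-methyl-6-(2,3,6-trimethoxy-5-nitrophenyl)oxan-2-yl acetate; 18 (S)-4-benzyl-3-propionyl-1,3-thiazolidine-2-thione
Product: 20 (S)-4-benzyl-3-{(R)-2-[(2R,3S,5S,6S)-3-methoxy-5-methyl-6-(2,3,6-trimethoxy-5-nitrophenyl)oxan-2-yl]propanoyl}-1,3-thiazolidine-2-thione, via trichlorotitanium enolate 19 (not isolated)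
Conditions: 18, TiCl4, i-Pr2NEt, CH2Cl2, −78 °C; then 17, SnCl4, −78 to −40 °C
Reagents that add atoms: none
Why: Acetal substitution: SnCl4 ionises the anomeric acetate to the C11 oxocarbenium ion, which the chelated Z titanium enolate should attack axially and anti to the axial C12 methoxy group while aryl and methyl stay equatorial (C11, 2,6-trans), on the enolate face opposite the benzyl group of the auxiliary (C10).

Step 14
Reactants: 20 (S)-4-benzyl-3-{(R)-2-[(2R,3S,5S,6S)-3-methoxy-5-methyl-6-(2,3,6-trimethoxy-5-nitrophenyl)oxan-2-yl]propanoyl}-1,3-thiazolidine-2-thione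
Product: 21 (R)-2-[(2R,3S,5S,6S)-3-methoxy-5-methyl-6-(2,3,6-trimethoxy-5-nitrophenyl)oxan-2-yl]propanal
Conditions: i-Bu2AlH, CH2Cl2, −78 °C
Reagents that add atoms: none
Why: Hydride reduction of the activated N-acyl thiazolidinethione stops at the aldehyde through a stable tetrahedral aluminate and releases the auxiliary.

Step 15
Reactants: 21 (R)-2-[(2R,3S,5S,6S)-3-methoxy-5-methyl-6-(2,3,6-trimethoxy-5-nitrophenyl)oxan-2-yl]propanal; 22 2-(triphenylphosphoranylidene)propanal
Product: 23 (S,E)-2-methyl-4-[(2R,3S,5S,6S)-3-methoxy-5-methyl-6-(2,3,6-trimethoxy-5-nitrophenyl)oxan-2-yl]pent-2-enal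
Conditions: toluene, 90 °C
Reagents that add atoms: none
Why: Wittig olefination with a stabilised ylide, which should give the E trisubstituted enal (C8=C9).

Step 16
Reactants: 23 (S,E)-2-methyl-4-[(2R,3S,5S,6S)-3-methoxy-5-methyl-6-(2,3,6-trimethoxy-5-nitrophenyl)oxan-2-yl]pent-2-enal; 24 allyl methyl ether
Product: 26 (3S,4S,5E,7S)-3-methoxy-5-methyl-7-[(2R,3S,5S,6S)-3-methoxy-5-methyl-6-(2,3,6-trimethoxy-5-nitrophenyl)oxan-2-yl]octa-1,5-dien-4-ol, via methoxyallyl diisopinocampheylborane 25 (not isolated)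
Conditions: 24, s-BuLi, THF, −78 °C; (+)-Ipc2BOMe (from (−)-α-pinene); BF3·OEt2; then 23, −78 °C; NaOH, H2O2
Reagents that add atoms: none
Why: Asymmetric (Z)-γ-methoxyallylboration through a closed chair transition state, in which the Z geometry gives the syn C6/C7 relation and the isopinocampheyl groups direct the attack to the Re face of the aldehyde (C7 S, reagent control).

Step 17
Reactants: 26 (3S,4S,5E,7S)-3-methoxy-5-methyl-7-[(2R,3S,5S,6S)-3-methoxy-5-methyl-6-(2,3,6-trimethoxy-5-nitrophenyl)oxan-2-yl]octa-1,5-dien-4-ol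
Product: 27 tert-butyldimethylsilyl ether of 26 at the C7 hydroxyl
Conditions: TBSOTf, 2,6-lutidine, CH2Cl2, −78 °C
Reagents that add atoms: tert-butyldimethylsilyl triflate, CC(C)(C)[Si](C)(C)OS(=O)(=O)C(F)(F)F
Why: Silylation of the secondary allylic alcohol with a silyl triflate and a hindered base.

Step 18
Reactants: 28 diethyl 2-methylmalonate; 29 iodoform
Product: 30 diethyl 2-(diiodomethyl)-2-methylmalonate
Conditions: NaH, Et2O, reflux
Reagents that add atoms: none
Why: C-alkylation of the malonate anion with iodoform.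

Step 19
Reactants: 30 diethyl 2-(diiodomethyl)-2-methylmalonate
Product: 31 (E)-3-iodo-2-methylprop-2-enoic acid
Conditions: KOH, EtOH/H2O, reflux; then HCl
Reagents that add atoms: potassium hydroxide, [K+].[OH-]
Why: Saponification, decarboxylation and elimination of HI should give the E iodoacrylic acid as the more stable isomer.

Step 20
Reactants: 27 tert-butyldimethylsilyl ether of 26; 31 (E)-3-iodo-2-methylprop-2-enoic acid
Product: 33 (2E,6S,7S,8E,10S)-7-[(tert-butyldimethylsilyl)oxy]-6-methoxy-2,8-dimethyl-10-[(2R,3S,5S,6S)-3-methoxy-5-methyl-6-(2,3,6-trimethoxy-5-nitrophenyl)oxan-2-yl]undeca-2,8-dienoic acid, via alkyl borabicyclononane 32 (not isolated)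
Conditions: 9-BBN, THF, rt; then 31, Pd(dppf)Cl2, AsPh3, Cs2CO3, DMF/H2O, rt; acidic work-up
Reagents that add atoms: none
Why: Anti-Markovnikov hydroboration of the terminal alkene followed by B-alkyl Suzuki–Miyaura coupling, which forms C3–C4 with retention of the E geometry of the alkenyl iodide.

Step 21
Reactants: 33 the nitro acid
Product: 34 (2E,6S,7S,8E,10S)-10-[(2R,3S,5S,6S)-6-(5-amino-2,3,6-trimethoxyphenyl)-3-methoxy-5-methyloxan-2-yl]-7-[(tert-butyldimethylsilyl)oxy]-6-methoxy-2,8-dimethylundeca-2,8-dienoic acid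
Conditions: Zn, NH4Cl, EtOH/H2O, 40 °C
Reagents that add atoms: none
Why: Dissolving-metal reduction of the nitroarene to the aniline, which leaves the alkenes, the enoic acid and the silyl ether alone.

Step 22
Reactants: 34 the amino acid
Product: 35 macrolactam (N–C1 amide of 34; arene 17,18,21-trimethoxy; C7 silyl ether)
Conditions: BOP-Cl, i-Pr2NEt, toluene, 85 °C, 1 mM
Reagents that add atoms: none
Why: Macrolactamisation through the mixed phosphinic anhydride under high dilution closes the 19-membered ansa ring.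

Step 23
Reactants: 35 macrolactam
Product: 36 C7 alcohol of 35
Conditions: HF·pyridine, pyridine, THF, 0 °C to rt
Reagents that add atoms: none
Why: Fluoride cleavage of the silyl ether.

Step 24
Reactants: 36 C7 alcohol of 35
Product: 38 CNP0204467.1, via methoxyquinone 37 (not isolated)
Conditions: (NH4)2Ce(NO3)6, MeCN/H2O, 0 °C; then Ba(OH)2, dioxane/H2O, rt; dilute HCl
Reagents that add atoms: water, O; barium hydroxide, [Ba+2].[OH-].[OH-]
Why: Oxidative demethylation of the dimethoxyarene by tetravalent cerium gives the quinone, and hydroxide then replaces the remaining methoxy group by addition–elimination at the vinylogous ester carbon C17.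

**Compound list**

1 | 2,5-dimethoxyphenol | COc1ccc(OC)c(O)c1 | starting material
2 | allyl bromide | C=CCBr | starting material
3 | 2-(allyloxy)-1,4-dimethoxybenzene | COc1ccc(OC)c(OCC=C)c1 | intermediate
4 | 2-allyl-3,6-dimethoxyphenol | COc1ccc(OC)c(CC=C)c1O | intermediate
5 | 3,6-dimethoxy-2-[(E)-prop-1-enyl]phenol | COc1ccc(OC)c(/C=C/C)c1O | intermediate
6 | dimethyl (S)-malate | O[C@H](C(=O)OC)CC(=O)OC | starting material
7 | dimethyl (S)-2-methoxysuccinate | CO[C@H](C(=O)OC)CC(=O)OC | intermediate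
8 | (S)-2-methoxysuccinic acid | CO[C@H](C(=O)O)CC(=O)O | intermediate
9 | (S)-2-methoxysuccinic anhydride | CO[C@H]1CC(=O)OC1=O | intermediate
10 | (S)-4-{3,6-dimethoxy-2-[(E)-prop-1-enyl]phenoxy}-3-methoxy-4-oxobutanoic acid | CO[C@H](C(=O)Oc1c(/C=C/C)c(OC)ccc1OC)CC(=O)O | intermediate
11 | 1-{3,6-dimethoxy-2-[(E)-prop-1-enyl]phenyl} 4-(1,3-dioxoisoindolin-2-yl) (S)-2-methoxysuccinate | CO[C@H](C(=O)Oc1c(/C=C/C)c(OC)ccc1OC)CC(=O)ON1C(=O)c2ccccc2C1=O | intermediate
12 | bridged dioxocarbenium ion (benzo-fused 2,8-dioxabicyclo[3.3.1]nonane cation) | CO[C@H]1C[C@H](C)[C@@H]2[O+]=C1Oc1c(OC)ccc(OC)c12 | intermediate (not isolated)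
13 | (3S,5S,6S)-6-(2-hydroxy-3,6-dimethoxyphenyl)-3-methoxy-5-methyloxan-2-one | CO[C@H]1C[C@H](C)[C@@H](c2c(O)c(OC)ccc2OC)OC1=O | intermediate
14 | (3S,5S,6S)-3-methoxy-5-methyl-6-(2,3,6-trimethoxyphenyl)oxan-2-one | CO[C@H]1C[C@H](C)[C@@H](c2c(OC)c(OC)ccc2OC)OC1=O | intermediate
15 | (3S,5S,6S)-3-methoxy-5-methyl-6-(2,3,6-trimethoxy-5-nitrophenyl)oxan-2-one | CO[C@H]1C[C@H](C)[C@@H](c2c(OC)c(OC)cc([N+](=O)[O-])c2OC)OC1=O | intermediate
16 | diisobutylaluminium lactolate of 15 | CO[C@H]1C[C@H](C)[C@@H](c2c(OC)c(OC)cc([N+](=O)[O-])c2OC)OC1O[Al](CC(C)C)CC(C)C | intermediate (not isolated)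
17 | (3S,5S,6S)-3-methoxy-5-methyl-6-(2,3,6-trimethoxy-5-nitrophenyl)oxan-2-yl acetate (anomer mixture) | CO[C@H]1C[C@H](C)[C@@H](c2c(OC)c(OC)cc([N+](=O)[O-])c2OC)OC1OC(C)=O | intermediate
18 | (S)-4-benzyl-3-propionyl-1,3-thiazolidine-2-thione | CCC(=O)N1C(=S)SC[C@@H]1Cc1ccccc1 | starting material
19 | trichlorotitanium (Z)-enolate of 18 | C/C=C(\O[Ti](Cl)(Cl)Cl)N1C(=S)SC[C@@H]1Cc1ccccc1 | intermediate (not isolated)
20 | (S)-4-benzyl-3-{(R)-2-[(2R,3S,5S,6S)-3-methoxy-5-methyl-6-(2,3,6-trimethoxy-5-nitrophenyl)oxan-2-yl]propanoyl}-1,3-thiazolidine-2-thione | CO[C@H]1C[C@H](C)[C@@H](c2c(OC)c(OC)cc([N+](=O)[O-])c2OC)O[C@@H]1[C@@H](C)C(=O)N1C(=S)SC[C@@H]1Cc1ccccc1 | intermediate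
21 | (R)-2-[(2R,3S,5S,6S)-3-methoxy-5-methyl-6-(2,3,6-trimethoxy-5-nitrophenyl)oxan-2-yl]propanal | CO[C@H]1C[C@H](C)[C@@H](c2c(OC)c(OC)cc([N+](=O)[O-])c2OC)O[C@@H]1[C@@H](C)C=O | intermediate
22 | 2-(triphenylphosphoranylidene)propanal | CC(C=O)=P(c1ccccc1)(c1ccccc1)c1ccccc1 | starting material
23 | (S,E)-2-methyl-4-[(2R,3S,5S,6S)-3-methoxy-5-methyl-6-(2,3,6-trimethoxy-5-nitrophenyl)oxan-2-yl]pent-2-enal | CO[C@H]1C[C@H](C)[C@@H](c2c(OC)c(OC)cc([N+](=O)[O-])c2OC)O[C@@H]1[C@@H](C)/C=C(\C)C=O | intermediate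
24 | allyl methyl ether | COCC=C | starting material
25 | [(Z)-3-methoxyallyl]diisopinocampheylborane (isopinocampheyl groups from (−)-α-pinene) | CO/C=C\CB([C@H]1C[C@H]2C[C@@H]([C@@H]1C)C2(C)C)[C@H]1C[C@H]2C[C@@H]([C@@H]1C)C2(C)C | intermediate (not isolated)
26 | (3S,4S,5E,7S)-3-methoxy-5-methyl-7-[(2R,3S,5S,6S)-3-methoxy-5-methyl-6-(2,3,6-trimethoxy-5-nitrophenyl)oxan-2-yl]octa-1,5-dien-4-ol | CO[C@H]1C[C@H](C)[C@@H](c2c(OC)c(OC)cc([N+](=O)[O-])c2OC)O[C@@H]1[C@@H](C)/C=C(\C)[C@H](O)[C@@H](OC)C=C | intermediate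
27 | tert-butyldimethylsilyl ether of 26 at the C7 hydroxyl | CO[C@H]1C[C@H](C)[C@@H](c2c(OC)c(OC)cc([N+](=O)[O-])c2OC)O[C@@H]1[C@@H](C)/C=C(\C)[C@H](O[Si](C)(C)C(C)(C)C)[C@@H](OC)C=C | intermediate
28 | diethyl 2-methylmalonate | CCOC(=O)C(C)C(=O)OCC | starting material
29 | iodoform | IC(I)I | starting material
30 | diethyl 2-(diiodomethyl)-2-methylmalonate | CCOC(=O)C(C)(C(I)I)C(=O)OCC | intermediate
31 | (E)-3-iodo-2-methylprop-2-enoic acid | C/C(=C\I)C(=O)O | intermediate
32 | B-alkyl-9-borabicyclo[3.3.1]nonane from 27 (boron on C4) | CO[C@H]1C[C@H](C)[C@@H](c2c(OC)c(OC)cc([N+](=O)[O-])c2OC)O[C@@H]1[C@@H](C)/C=C(\C)[C@H](O[Si](C)(C)C(C)(C)C)[C@@H](OC)CCB1C2CCCC1CCC2 | intermediate (not isolated)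
33 | (2E,6S,7S,8E,10S)-7-[(tert-butyldimethylsilyl)oxy]-6-methoxy-2,8-dimethyl-10-[(2R,3S,5S,6S)-3-methoxy-5-methyl-6-(2,3,6-trimethoxy-5-nitrophenyl)oxan-2-yl]undeca-2,8-dienoic acid | CO[C@H]1C[C@H](C)[C@@H](c2c(OC)c(OC)cc([N+](=O)[O-])c2OC)O[C@@H]1[C@@H](C)/C=C(\C)[C@H](O[Si](C)(C)C(C)(C)C)[C@@H](OC)CC/C=C(\C)C(=O)O | intermediate
34 | amino acid: 33 with the nitro group reduced to NH2 | CO[C@H]1C[C@H](C)[C@@H](c2c(OC)c(OC)cc(N)c2OC)O[C@@H]1[C@@H](C)/C=C(\C)[C@H](O[Si](C)(C)C(C)(C)C)[C@@H](OC)CC/C=C(\C)C(=O)O | intermediate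
35 | macrolactam (N–C1 amide of 34; arene 17,18,21-trimethoxy; C7 silyl ether) | CO[C@H]1C[C@H](C)[C@@H]2O[C@@H]1[C@@H](C)/C=C(\C)[C@H](O[Si](C)(C)C(C)(C)C)[C@@H](OC)CC/C=C(\C)C(=O)Nc1cc(OC)c(OC)c2c1OC | intermediate
36 | C7 alcohol of 35 | CO[C@H]1C[C@H](C)[C@@H]2O[C@@H]1[C@@H](C)/C=C(\C)[C@H](O)[C@@H](OC)CC/C=C(\C)C(=O)Nc1cc(OC)c(OC)c2c1OC | intermediate
37 | 17-O-methyl ether of the target (para-quinone) | CO[C@H]1C[C@H](C)[C@@H]2O[C@@H]1[C@@H](C)/C=C(\C)[C@H](O)[C@@H](OC)CC/C=C(\C)C(=O)NC1=CC(=O)C(OC)=C2C1=O | intermediate (not isolated)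
38 | CNP0204467.1 | CO[C@H]1C[C@H](C)[C@@H]2O[C@@H]1[C@@H](C)/C=C(\C)[C@H](O)[C@@H](OC)CC/C=C(\C)C(=O)NC1=CC(=O)C(O)=C2C1=O | target

**Count and risks**

Total step count: 24. Longest linear sequence: 19 steps (steps 1–3 or 4–6, then 7–17 and 20–24).

Steps most likely to fail:

Step 9 (Proposed new method). The eight-membered ring closure of the primary radical may be slower than hydrogen abstraction or bimolecular addition, and the facial selectivity at C14 may be lower than the chair model predicts. Fallback from 5 and 9, returning at 13, with the known intermolecular reaction: 5 is silylated (TBSCl, imidazole) to tert-butyl{3,6-dimethoxy-2-[(E)-prop-1-enyl]phenoxy}dimethylsilane F1. Anhydride 9 is opened with methanol at the same carbonyl to (S)-3,4-dimethoxy-4-oxobutanoic acid F2, which is converted (N-hydroxyphthalimide, DIC) into its N-acyloxyphthalimide F3. F3 and an excess of F1 undergo the photoredox decarboxylative hydroxyalkylation of the styrene (fac-Ir(ppy)3, MeCN/H2O, blue LEDs) to the benzylic alcohol F4, formed as a mixture at C14 and C15. Bu4NF and then PPTS in warm toluene remove the silyl group and close the lactone, C15 equilibrating through the ortho-quinone methide to aryl trans to methyl. The C14 epimer is removed by chromatography to leave 13.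

Step 13. The facial preferences of the auxiliary and of the ring may be mismatched, and the Lewis acid may ionise the benzylic C15–O bond and scramble C15. Fallback from 17, returning at 23: axial allylation of the oxocarbenium ion with (E)-crotyltrimethylsilane and BF3·OEt2 in CH2Cl2 at −78 °C gives the crotyl C-glycoside F5 (C10 epimers separated). Cross metathesis of F5 with methacrolein (second-generation Hoveyda–Grubbs catalyst, CH2Cl2, 40 °C) gives enal 23 directly, so steps 14 and 15 are not needed.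

Step 22. Acylation of the hindered aniline at high dilution may be slow and oligomerisation may take over. Fallback from 27, returning at 35, with the ring closed at C3–C4: 27 is reduced (Zn, NH4Cl) to the aniline F6. Acid 31 is converted with oxalyl chloride and catalytic DMF into (E)-3-iodo-2-methylprop-2-enoyl chloride F7, which acylates F6 (pyridine, CH2Cl2) to the iodoacrylamide F8. Hydroboration of the terminal alkene with 9-BBN gives the borane F9, and slow addition of F9 to Pd(dppf)Cl2, AsPh3 and Cs2CO3 in DMF/THF/H2O closes the macrocycle by intramolecular B-alkyl Suzuki–Miyaura coupling to 35.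

**Further compounds**

F1 | step 9 | tert-butyl{3,6-dimethoxy-2-[(E)-prop-1-enyl]phenoxy}dimethylsilane | COc1ccc(OC)c(/C=C/C)c1O[Si](C)(C)C(C)(C)C
F2 | step 9 | (S)-3,4-dimethoxy-4-oxobutanoic acid | CO[C@H](C(=O)OC)CC(=O)O
F3 | step 9 | 4-(1,3-dioxoisoindolin-2-yl) 1-methyl (S)-2-methoxysuccinate | CO[C@H](C(=O)OC)CC(=O)ON1C(=O)c2ccccc2C1=O
F4 | step 9 | methyl (2S,4S,5S)-5-{2-[(tert-butyldimethylsilyl)oxy]-3,6-dimethoxyphenyl}-5-hydroxy-2-methoxy-4-methylpentanoate | CO[C@H](C(=O)OC)C[C@H](C)[C@@H](c1c(O[Si](C)(C)C(C)(C)C)c(OC)ccc1OC)O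
F5 | step 13 | (2R,3S,5S,6S)-2-[(S)-but-3-en-2-yl]-3-methoxy-5-methyl-6-(2,3,6-trimethoxy-5-nitrophenyl)oxane | CO[C@H]1C[C@H](C)[C@@H](c2c(OC)c(OC)cc([N+](=O)[O-])c2OC)O[C@@H]1[C@@H](C)C=C
F6 | step 22 | aniline from 27 (nitro group reduced to NH2) | CO[C@H]1C[C@H](C)[C@@H](c2c(OC)c(OC)cc(N)c2OC)O[C@@H]1[C@@H](C)/C=C(\C)[C@H](O[Si](C)(C)C(C)(C)C)[C@@H](OC)C=C
F7 | step 22 | (E)-3-iodo-2-methylprop-2-enoyl chloride | C/C(=C\I)C(Cl)=O
F8 | step 22 | N-aryl (E)-3-iodo-2-methylprop-2-enamide of F6 | CO[C@H]1C[C@H](C)[C@@H](c2c(OC)c(OC)cc(NC(=O)/C(C)=C/I)c2OC)O[C@@H]1[C@@H](C)/C=C(\C)[C@H](O[Si](C)(C)C(C)(C)C)[C@@H](OC)C=C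
F9 | step 22 | B-alkyl-9-borabicyclo[3.3.1]nonane from F8 | CO[C@H]1C[C@H](C)[C@@H](c2c(OC)c(OC)cc(NC(=O)/C(C)=C/I)c2OC)O[C@@H]1[C@@H](C)/C=C(\C)[C@H](O[Si](C)(C)C(C)(C)C)[C@@H](OC)CCB1C2CCCC1CCC2
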